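(The readings were computed on assumed constants; scatter was added.)

| flask | substrate | partner | protic impurity | remark | time |
|---|---|---|---|---|---|
| midnight | 0.028 M | 0.60 equiv | 2.8 mM | run made earlier |  |
| noon | 0.019 M | 0.60 equiv | 2.8 mM | run made earlier |  |
| autumn | 0.042 M | 0.60 equiv | 2.8 mM | run made earlier |  |
| ash | 0.028 M (fed, over 5.00 h) | 0.600 equiv | 2.80 mM | all but substrate at the start; substrate goes in evenly over 5.00 h, the run ends at 5.0 h | 5.0 h |
| elm | 0.028 M | 0.600 equiv | 2.80 mM | a closed flask charged with all of it at once and left for 5.0 h | 5.0 h |
| cedar | 0.028 M | 0.600 equiv (fed, over 5.00 h) | 2.80 mM | all but partner at the start; partner goes in evenly over 5.00 h, the run ends at 5.0 h | 5.0 h |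
| birch | 0.028 M | 0.600 equiv | 2.80 mM | one stirred flow tank at steady state, fed with the mixture as stated, mean residence time 5.0 h |  |

- midnight (time / h: target / %, substrate / %): 0.200: 4.2, 95.4; 0.667: 10.8, 89.0; 1.00: 14.9, 85.4; 1.50: 18.3, 81.1; 2.50: 24.8, 75.5; 3.00: 27.0, 73.2
- noon (time / h: target / %, substrate / %): 0.833: 8.3, 92.1; 1.50: 11.9, 87.9; 2.50: 16.3, 82.9; 3.00: 18.5, 82.1; 4.00: 21.4, 79.0; 5.00: 23.7, 76.3
- autumn (time / h: target / %, substrate / %): 0.417: 12.8, 87.3; 0.667: 17.7, 82.3; 1.00: 22.6, 77.4; 2.00: 31.6, 68.2; 3.00: 36.9, 63.0; 5.00: 42.0, 57.9

(standard deviation of a reading: 0.3 percentage points)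

- the stated concentrations are those of everything mixed, before any reaction; amounts are the same in each set-up
- the feed brings no volume worth counting
- the earlier runs were made in a closed, stirred flask

- the set-up with the highest amount of target at the outlet or at the end, in percent of the substrate put in ("none" if the first two lie within 2 percentage points) (ash / elm / cedar / birch / none)
- amount of target at the outlet or at the end, in percent of the substrate put in, ash
- amount of target at the outlet or at the end, in percent of the substrate put in, elm
- amount of target at the outlet or at the end, in percent of the substrate put in, cedar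
- amount of target at the outlet or at the end, in percent of the substrate put in, birch

The number was 2.50 h: the contact time, my name for the mean residence time of a molecule fed evenly over 5.00 h. I took the set-ups in turn and read each from the runs.

Charging at once came first. Midnight had elm's charge but stopped at 3.00 h. Noon and autumn reached 5.00 h, and elm's substrate stood a factor 1.47 above noon and 1.50 below autumn. So I took the mean of their last readings:

elm: mean of 23.7% and 42.0% = 32.9%

Feeding substrate came next. The average molecule of ash met partner for 2.50 h, so I read midnight there:

ash: midnight at 2.50 h = 24.8%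

I held this as an upper estimate. The midnight curve flattened, rising faster early than late, and the mean of a flattening curve over evenly spread ages lies below its value at the mean age.

Feeding partner has the same contact time. But I assumed that the protic impurity took the first 16.7% of cedar's feed. On that assumption, the working partner in cedar had a shorter contact time:

cedar: 2.08 h, between midnight's 18.3% and 24.8%

So I put cedar below ash.

In the tank, birch's mean stay equals 5.0 h, but its median stay is 3.47 h. The nearest midnight reading was 27.0% at 3.00 h, so I put birch below elm.

The forecast chose elm: elm 33%, birch 22.3%, ash 18.5%, cedar 15%. Its ground for the fed flasks was “Feeding wastes the early active period.” Its ash stood lower than my reading.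

Elm gave 33.2%, birch 25.4%, ash 23.1% and cedar 18.9%, so elm was best.

substrate + partner → target, rate k1*[substrate]*[partner]^1.5 (k = 108 L¹·⁵ mol⁻¹·⁵ h⁻¹); partner + protic impurity → quenched reagent (k = 145 L mol⁻¹ h⁻¹); 2 substrate → self-condensation product (k = 0.00241 L mol⁻¹ h⁻¹) Ash ended 1.7 percentage points under the midnight reading at 2.50 h. The neighbour of ash with 0.048 M of substrate had the same contact time, 2.50 h. Autumn, at 0.042 M, read 31.6% at 2.00 h and 36.9% at 3.00 h, and the neighbour ended at 35.5%.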